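**Assumptions:** The target (5-hydroxy-6,7,8,4'-tetramethoxyflavone, gardenin B / 5-O-desmethyltangeretin) has no stereocentres, so "single enantiomer" does not apply. Compound 1 (CAS 3162-28-5) is taken as a catalogue compound from flavonoid-intermediate suppliers; I could not verify this here.

## Retrosynthetic overview

1. Target 5 ⇐ tangeretin 4 by chelation-directed cleavage of the peri (C5) methyl ether only.
2. 4 ⇐ 2'-hydroxychalcone 3 by oxidative cyclisation, which forms the O1–C2 bond and the C2=C3 double bond.
3. 3 ⇐ acetophenone 1 + 4-methoxybenzaldehyde 2 by Claisen–Schmidt condensation (Cα–Cβ bond).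
4. Ring order: the A ring (from 1) and B ring (from 2) are bought intact; only the pyran-4-one C ring is built, in step 2.

## Route

**Step 1**
Reactants: 1, 2'-hydroxy-3',4',5',6'-tetramethoxyacetophenone; 2, 4-methoxybenzaldehyde (p-anisaldehyde)
Product: 3, (E)-1-(2-hydroxy-3,4,5,6-tetramethoxyphenyl)-3-(4-methoxyphenyl)prop-2-en-1-one
Conditions: 2 (1.2 equiv), 50% aq. KOH (excess), EtOH, 0 °C → rt, 24–48 h; then 2 M HCl to pH ~3
Reagents that add atoms: none (all product atoms come from 1 and 2; water is lost)
Why: Claisen–Schmidt (crossed aldol) condensation of the methyl ketone enolate with a non-enolisable aldehyde, with E1cB dehydration giving the conjugated E-enone; any flavanone formed by ring closure is carried forward, since step 2 converts it to the same product.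

**Step 2**
Reactants: 3, the 2'-hydroxychalcone
Product: 4, 5,6,7,8-tetramethoxy-2-(4-methoxyphenyl)-4H-chromen-4-one (tangeretin)
Conditions: I2 (10 mol %), DMSO, 130 °C, 2–3 h; aq. Na2S2O3 work-up
Reagents that add atoms: none (net loss of 2 H)
Why: I2/DMSO oxidative cyclisation: 6-endo oxa-Michael addition of the 2'-OH, α-iodination and loss of HI give the flavone, with DMSO re-oxidising HI to I2; the A ring is fully substituted, so it cannot be iodinated.

**Step 3**
Reactants: 4, tangeretin
Product: 5, 5-hydroxy-6,7,8-trimethoxy-2-(4-methoxyphenyl)-4H-chromen-4-one (target)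
Conditions: BCl3 (1.2 equiv, 1 M in CH2Cl2), CH2Cl2, −10 → 0 °C, 1–2 h; then aq. HCl/MeOH to hydrolyse the boron chelate
Reagents that add atoms: none (net loss of CH2 as MeCl)
Why: Chelation-controlled selective O-demethylation: boron binds the C4 carbonyl and the peri 5-OMe in a six-membered chelate, so chloride removes only that methyl; the 6-, 7-, 8- and 4'-OMe groups cannot chelate and survive at low temperature with near-stoichiometric reagent.

## Compound list

1 | 2'-hydroxy-3',4',5',6'-tetramethoxyacetophenone | CC(=O)c1c(O)c(OC)c(OC)c(OC)c1OC | starting material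
2 | 4-methoxybenzaldehyde | COc1ccc(C=O)cc1 | starting material
3 | (E)-2'-hydroxy-3',4',5',6',4-pentamethoxychalcone | COc1ccc(/C=C/C(=O)c2c(O)c(OC)c(OC)c(OC)c2OC)cc1 | intermediate
4 | tangeretin (5,6,7,8,4'-pentamethoxyflavone) | COc1ccc(-c2cc(=O)c3c(OC)c(OC)c(OC)c(OC)c3o2)cc1 | intermediate
5 | 5-hydroxy-6,7,8,4'-tetramethoxyflavone | COc1ccc(-c2cc(=O)c3c(O)c(OC)c(OC)c(OC)c3o2)cc1 | target

## Summary

Total steps: 3. Longest linear sequence: 3.

Steps most likely to fail, with fallbacks:

1. **Step 3 (over-demethylation at C6, or incomplete reaction).** Fallback: avoid demethylation altogether by never methylating the 5-OH. Start from acacetin (5,7-dihydroxy-4'-methoxyflavone), dibrominate at C6/C8 with NBS, replace both bromides with methoxide (NaOMe/CuBr, DMF–MeOH), then methylate only the non-chelated 7-OH (MeI, K2CO3).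
2. **Step 1 (slow condensation of the di-ortho-substituted ketone, Cannizzaro loss of aldehyde, chalcone/flavanone mixtures).** Fallback: Baker–Venkataraman route, which replaces steps 1 and 2. O-acylate 1 with 4-methoxybenzoyl chloride, rearrange with KOH/pyridine to the 1,3-diketone, and cyclodehydrate with AcOH/H2SO4 directly to 4; no oxidation is needed.
3. **Step 2 (stalling at the flavanone, or HI-induced partial 5-demethylation giving a 4/5 mixture).** A 4/5 mixture can simply be taken into step 3. Fallback if oxidation fails: make ring closure and oxidation separate steps by isomerising 3 to the flavanone (NaOAc, EtOH, reflux) and dehydrogenating it with DDQ in dioxane.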